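**Plan**

1. Locants used in the text only (elemane numbering): carbocycle = C5–C10 (C10 quaternary, CH3 and vinyl C1=C2; C5 carries C4(=C3H2)–C15HO; C6 OAng; C9 OAc); lactone = O–C8, C7, C11(=C13H2), C12.
2. Retrosynthesis: enal ⇒ allylic silyl ether; cut C5–C6 (ring-closing allylboration), then C9–C10 (intermolecular allylboration), then C6–C7 (radical addition of a C1 acetal to a butenolide) and C11=C13.
3. Enabling feature: the ring holds two homoallylic-alcohol units on adjacent carbons, O–C9–C10(–C1=C2) and O–C6–C5(–C4=C3H2). C10 and C5 can therefore come from one 2,4-dienyl unit C2–C1=C10–C5=C4–C3 that acts twice as an allyl nucleophile on a trans-4,5-difunctional butyrolactone.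
4. Forward order: γ-lactone first (chiral pool), then its two one-carbon arms and the exocyclic methylene, then union at C9–C10, last the cyclohexane by C5–C6.
5. Stereochemistry: C8 from the (R)-lactone; C7 by anti radical addition; C9 by Cornforth/Felkin–Anh addition; C10, then C5 and C6, by two Zimmerman–Traxler allylborations whose alkene geometries come from a cis-silaboration and a trans-hydroalumination; the diequatorial trans-lactone fixes the chair.
6. The acetate and angelate go on as each carbinol appears; the enal oxidation level is set last.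

Key step: step 15

Assumption: compounds 1, 2, 4, 9, 14 and 29 are purchased.

**Route**

Step 1
Reactants: 1 tert-butyl(diphenyl)(prop-2-yn-1-yloxy)silane; 2 2-(dimethylphenylsilyl)-4,4,5,5-tetramethyl-1,3,2-dioxaborolane
Product: 3 tert-butyl{[(2Z)-2-(dimethylphenylsilyl)-3-(pinacolboryl)prop-2-en-1-yl]oxy}diphenylsilane (Si and B cis)
Conditions: Pd(OAc)2 (2 mol%), t-OctNC (30 mol%), toluene, 110 °C
Reagents that add atoms: none
Why: Pd/isocyanide-catalysed cis-silaboration of a terminal alkyne (Si–B oxidative addition, syn insertion) should put boron on the terminal carbon and silicon on the internal one, which fixes the later C5=C4 geometry here.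

Step 2
Reactants: 4 but-2-yn-1-ol
Product: 6 (Z)-3-iodobut-2-en-1-ol, via alkenylalanate 5 (not isolated)
Conditions: Red-Al, THF, 0 °C to rt; then I2, −78 to 0 °C; aq. Rochelle salt
Reagents that add atoms: iodine, II
Why: Hydroxyl-directed trans-hydroalumination of the propargylic alcohol gives the cyclic alkenylalanate with Al on C3 cis to CH2O, and iodinolysis with retention should give the Z iodide (I cis to CH2OH).

Step 3
Reactants: 3 silylboryl alkene; 6 (Z)-3-iodobut-2-en-1-ol
Product: 7 (2Z,4Z)-6-(tert-butyldiphenylsilyloxy)-5-(dimethylphenylsilyl)-3-methylhexa-2,4-dien-1-ol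
Conditions: Pd(dppf)Cl2 (5 mol%), aq. K3PO4, THF, 50 °C
Reagents that add atoms: none
Why: Suzuki–Miyaura coupling at the C–B bond with retention at both alkenes should join the future C10 (iodide carbon) to the future C5 (boron carbon), the alkenylsilane and the free alcohol being inert.

Step 4
Reactants: 7 dienol
Product: 8 2-[(2Z,4Z)-6-(tert-butyldiphenylsilyloxy)-5-(dimethylphenylsilyl)-3-methylhexa-2,4-dien-1-yl]-4,4,5,5-tetramethyl-1,3,2-dioxaborolane
Conditions: B2pin2, [Pd(MeCN)4](BF4)2 (5 mol%), DMSO/MeOH, rt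
Reagents that add atoms: bis(pinacolato)diboron, CC1(C)OB(OC1(C)C)B1OC(C)(C)C(C)(C)O1
Why: Pd-catalysed borylation of the allylic C–OH through an η3-allyl complex should deliver boron to the primary terminus, and the geometry at the fully substituted terminus is expected to persist because syn/anti exchange there would need Pd σ-bonded to that carbon.

Step 5
Reactants: 9 (R)-5-(hydroxymethyl)oxolan-2-one
Product: 10 (R)-5-[(tert-butyldiphenylsilyloxy)methyl]oxolan-2-one
Conditions: TBDPSCl, imidazole, DMF, rt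
Reagents that add atoms: tert-butyl(chloro)diphenylsilane, CC(C)(C)[Si](Cl)(c1ccccc1)c1ccccc1
Why: Standard silylation masks the primary alcohol for the two enolate steps.

Step 6
Reactants: 10 silyl lactone
Product: 13 (R)-5-[(tert-butyldiphenylsilyloxy)methyl]furan-2(5H)-one, via selenide 11 (not isolated), via selenoxide 12 (not isolated)
Conditions: LDA, THF, −78 °C; PhSeBr; then 30% H2O2, pyridine, CH2Cl2, 0 °C to rt
Reagents that add atoms: none
Why: α-Selenenylation of the lactone enolate and selenoxide syn-elimination (only the C4 hydrogens are available) should give the butenolide without touching the C5 stereocentre.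

Step 7
Reactants: 13 butenolide; 14 1,3-dioxolane
Product: 15 (4R,5R)-5-[(tert-butyldiphenylsilyloxy)methyl]-4-(1,3-dioxolan-2-yl)oxolan-2-one (trans)
Conditions: hν (350 nm), Ph2CO (10 mol%), neat 14, rt
Reagents that add atoms: none
Why: Benzophenone-sensitised hydrogen abstraction gives the nucleophilic 1,3-dioxolan-2-yl radical, whose Giese-type addition to the butenolide β-carbon should occur anti to the silyloxymethyl group, setting C7 trans to C8 and bringing C6 in as a masked aldehyde.

Step 8
Reactants: 15 acetal lactone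
Product: 18 (4R,5R)-5-[(tert-butyldiphenylsilyloxy)methyl]-4-(1,3-dioxolan-2-yl)-3-methylideneoxolan-2-one, via Mannich base 16 (not isolated), via ammonium iodide 17 (not isolated)
Conditions: LDA, THF, −78 °C; CH2=NMe2+ I−, −78 °C to rt; then MeI, MeOH; then aq. NaHCO3, CH2Cl2
Reagents that add atoms: dimethylmethylideneammonium iodide (Eschenmoser's salt), C=[N+](C)C.[I-]
Why: Mannich alkylation of the lactone enolate, N-methylation and E1cB (Hofmann-type) elimination is the standard α-methylenation of γ-lactones and should install C11=C13.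

Step 9
Reactants: 18 methylene lactone
Product: 19 (4R,5R)-4-(1,3-dioxolan-2-yl)-5-(hydroxymethyl)-3-methylideneoxolan-2-one
Conditions: HF·pyridine, pyridine, THF, 0 °C to rt
Reagents that add atoms: none
Why: Buffered fluoride cleaves the silyl ether under conditions too mild to open the dioxolane or add to the α-methylene lactone.

Step 10
Reactants: 19 alcohol
Product: 20 (2R,3R)-3-(1,3-dioxolan-2-yl)-4-methylidene-5-oxooxolane-2-carbaldehyde
Conditions: DMP, pyridine, CH2Cl2, 0 °C; used crude
Reagents that add atoms: none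
Why: Buffered Dess–Martin oxidation should give the α-acyloxy aldehyde (C9) without epimerising C8.

Step 11
Reactants: 20 aldehyde; 8 allylboronate
Product: 22 (4R,5R)-5-[(1S,2S,3Z)-5-(tert-butyldiphenylsilyloxy)-4-(dimethylphenylsilyl)-2-ethenyl-1-hydroxy-2-methylpent-3-en-1-yl]-4-(1,3-dioxolan-2-yl)-3-methylideneoxolan-2-one, via borate ester 21 (not isolated)
Conditions: 4 Å MS, toluene, rt to 45 °C; then aq. pH 7 buffer
Reagents that add atoms: none
Why: Thermal allylboration through a Zimmerman–Traxler chair should attack the aldehyde anti to the lactone oxygen on C8 (Cornforth/polar Felkin–Anh, sets C9) with the dienyl carbon cis to CH2B axial and CH3 equatorial, which sets the quaternary C10 and leaves its vinyl group gauche to the C9 oxygen; attack through the γ-carbon is the only six-membered array open to the pentadienyl boronate.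

Step 12
Reactants: 22 alcohol
Product: 23 C9 acetate of 22
Conditions: Ac2O, pyridine, DMAP (cat.), CH2Cl2, rt
Reagents that add atoms: acetic anhydride, CC(=O)OC(C)=O
Why: Acetylation installs the C9 acetate of the target and removes the free hydroxyl before the metal-mediated steps.

Step 13
Reactants: 23 alkenylsilane
Product: 24 alkenyl iodide (I in place of SiMe2Ph, cis to C10; 3Z)
Conditions: NIS, MeCN/ClCH2CN (4:1), 0 °C to rt
Reagents that add atoms: N-iodosuccinimide, O=C1CCC(=O)N1I
Why: Electrophilic ipso-iododesilylation proceeds through a β-silyl cation with retention, so iodine should end cis to C10, and the vinylsilane is far more nucleophilic than the vinyl group or the enoate.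

Step 14
Reactants: 24 alkenyl iodide
Product: 25 allylboronate (CH2Bpin in place of I, cis to C10; 3E by CIP)
Conditions: ICH2Bpin, Zn dust, THF, rt; then 24, Pd(PPh3)4 (5 mol%), THF, rt to 40 °C
Reagents that add atoms: 2-(iodomethyl)-4,4,5,5-tetramethyl-1,3,2-dioxaborolane (as its zinc reagent), CC1(C)OB(CI)OC1(C)C
Why: Negishi coupling of the alkenyl iodide with borylmethylzinc iodide proceeds with retention and tolerates esters and acetals, and should give an allylboronate that, unlike allyl-Cr, -Zn or -In species, holds its geometry.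

Step 15
Reactants: 25 allylboronate acetal
Product: 28 9α-acetoxy-15-(tert-butyldiphenylsilyloxy)-6β-hydroxyelema-1,3,11(13)-trien-12,8α-olide, via aldehyde 26 (not isolated), via cyclic borate 27 (not isolated)
Conditions: LiBF4, MeCN/H2O (50:1), 40 °C; then aq. NaHCO3
Reagents that add atoms: water, O
Why: Hydrolysis of the dioxolane frees the C6 aldehyde, which binds the allylic boron and is attacked by the γ-carbon C5 with allylic transposition (SE2′); the closest known reaction type is the intramolecular allylboration of an ω-oxo allylboronate released from its acetal. The cyclohexane C5–C10 closes by C5–C6 bond formation, 6-exo-trig at the carbonyl, with C4=C3 ending exocyclic as the 2-(silyloxymethyl)allyl unit. C5 and C6 are set together by the alkene geometry: CH2B cis to C10 forces the tether axial in the Zimmerman–Traxler chair, which puts the new C6–O axial (β) and the C4 group equatorial (β), i.e. cis. The face that reacts is fixed by the existing centres, because only one chair of the forming ring keeps the trans-lactone bonds at C7 and C8 diequatorial, and in it the C9 acetate and C10 methyl are axial as in the target. The step needs stereospecific transfer (no E/Z leakage, no open or boat array) and chemoselectivity for the aldehyde over lactone, acetate and enoate; the configurationally stable pinacol boronate, the near-neutral medium and intramolecularity should secure both.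

Step 16
Reactants: 28 alcohol; 29 angelic acid
Product: 31 9α-acetoxy-6β-angeloyloxy-15-(tert-butyldiphenylsilyloxy)elema-1,3,11(13)-trien-12,8α-olide, via mixed anhydride 30 (not isolated)
Conditions: 29, 2,4,6-Cl3C6H2COCl, Et3N, toluene, rt; then 28, toluene, 80 °C
Reagents that add atoms: none
Why: Yamaguchi-type acylation with the preformed mixed anhydride and no DMAP should esterify the hindered axial C6 hydroxyl while keeping the Z (angelate) geometry.

Step 17
Reactants: 31 silyl ether
Product: 32 9α-acetoxy-6β-angeloyloxy-15-hydroxyelema-1,3,11(13)-trien-12,8α-olide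
Conditions: HF·pyridine, pyridine, THF, 0 °C to rt
Reagents that add atoms: none
Why: Buffered fluoride removes the allylic TBDPS ether; esters, lactone and alkenes are inert to it.

Step 18
Reactants: 32 allylic alcohol
Product: 33 9α-acetoxy-6β-angeloyloxy-15-oxoelema-1,3,11(13)-trien-12,8α-olide (target)
Conditions: DMP, pyridine, CH2Cl2, 0 °C
Reagents that add atoms: none
Why: Dess–Martin oxidation of the primary allylic alcohol should give the 2-substituted acrolein without isomerising the angelate or epimerising C5.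

**Compound list**

1 | tert-butyl(diphenyl)(prop-2-yn-1-yloxy)silane | C#CCO[Si](c1ccccc1)(c1ccccc1)C(C)(C)C | starting material
2 | 2-(dimethylphenylsilyl)-4,4,5,5-tetramethyl-1,3,2-dioxaborolane | C[Si](C)(c1ccccc1)B1OC(C)(C)C(C)(C)O1 | starting material
3 | tert-butyl{[(2Z)-2-(dimethylphenylsilyl)-3-(pinacolboryl)prop-2-en-1-yl]oxy}diphenylsilane | CC(C)(C)[Si](c1ccccc1)(c1ccccc1)OC/C([Si](C)(C)c1ccccc1)=C/B1OC(C)(C)C(C)(C)O1 | intermediate
4 | but-2-yn-1-ol | CC#CCO | starting material
5 | sodium 2,2-bis(2-methoxyethoxy)-3-methyl-2,5-dihydro-1,2-oxaaluminol-2-uide (alkenylalanate) | CC1=CCO[Al-]1(OCCOC)OCCOC.[Na+] | intermediate (not isolated)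
6 | (Z)-3-iodobut-2-en-1-ol | C/C(I)=C/CO | intermediate
7 | (2Z,4Z)-6-(tert-butyldiphenylsilyloxy)-5-(dimethylphenylsilyl)-3-methylhexa-2,4-dien-1-ol | OC/C=C(/C)\C=C(/[Si](C)(C)c1ccccc1)CO[Si](c1ccccc1)(c1ccccc1)C(C)(C)C | intermediate
8 | 2-[(2Z,4Z)-6-(tert-butyldiphenylsilyloxy)-5-(dimethylphenylsilyl)-3-methylhexa-2,4-dien-1-yl]-4,4,5,5-tetramethyl-1,3,2-dioxaborolane | CC1(C)OB(C/C=C(/C)\C=C(/[Si](C)(C)c2ccccc2)CO[Si](c2ccccc2)(c2ccccc2)C(C)(C)C)OC1(C)C | intermediate
9 | (R)-5-(hydroxymethyl)oxolan-2-one | OC[C@@H]1OC(=O)CC1 | starting material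
10 | (R)-5-[(tert-butyldiphenylsilyloxy)methyl]oxolan-2-one | CC(C)(C)[Si](c1ccccc1)(c1ccccc1)OC[C@@H]1OC(=O)CC1 | intermediate
11 | (3S,5R)-5-[(tert-butyldiphenylsilyloxy)methyl]-3-(phenylselanyl)oxolan-2-one | CC(C)(C)[Si](c1ccccc1)(c1ccccc1)OC[C@@H]1OC(=O)[C@@H]([Se]c2ccccc2)C1 | intermediate (not isolated)
12 | selenoxide of 11 (both configurations at Se) | CC(C)(C)[Si](c1ccccc1)(c1ccccc1)OC[C@@H]1OC(=O)[C@@H]([Se](=O)c2ccccc2)C1 | intermediate (not isolated)
13 | (R)-5-[(tert-butyldiphenylsilyloxy)methyl]furan-2(5H)-one | CC(C)(C)[Si](c1ccccc1)(c1ccccc1)OC[C@@H]1OC(=O)C=C1 | intermediate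
14 | 1,3-dioxolane | C1COCO1 | starting material
15 | (4R,5R)-5-[(tert-butyldiphenylsilyloxy)methyl]-4-(1,3-dioxolan-2-yl)oxolan-2-one | CC(C)(C)[Si](c1ccccc1)(c1ccccc1)OC[C@@H]1OC(=O)C[C@H]1C1OCCO1 | intermediate
16 | (3S,4R,5R)-3-[(dimethylamino)methyl] derivative of 15 (Mannich base) | CC(C)(C)[Si](c1ccccc1)(c1ccccc1)OC[C@@H]1OC(=O)[C@H](CN(C)C)[C@H]1C1OCCO1 | intermediate (not isolated)
17 | trimethylammonium iodide of 16 | CC(C)(C)[Si](c1ccccc1)(c1ccccc1)OC[C@@H]1OC(=O)[C@H](C[N+](C)(C)C)[C@H]1C1OCCO1.[I-] | intermediate (not isolated)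
18 | (4R,5R)-5-[(tert-butyldiphenylsilyloxy)methyl]-4-(1,3-dioxolan-2-yl)-3-methylideneoxolan-2-one | CC(C)(C)[Si](c1ccccc1)(c1ccccc1)OC[C@@H]1OC(=O)C(=C)[C@H]1C1OCCO1 | intermediate
19 | (4R,5R)-4-(1,3-dioxolan-2-yl)-5-(hydroxymethyl)-3-methylideneoxolan-2-one | OC[C@@H]1OC(=O)C(=C)[C@H]1C1OCCO1 | intermediate
20 | (2R,3R)-3-(1,3-dioxolan-2-yl)-4-methylidene-5-oxooxolane-2-carbaldehyde | O=C[C@@H]1OC(=O)C(=C)[C@H]1C1OCCO1 | intermediate
21 | pinacol borate ester of 22 | C=C[C@](/C=C(\[Si](C)(C)c1ccccc1)CO[Si](c1ccccc1)(c1ccccc1)C(C)(C)C)(C)[C@H](OB1OC(C)(C)C(C)(C)O1)[C@@H]1OC(=O)C(=C)[C@H]1C1OCCO1 | intermediate (not isolated)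
22 | (4R,5R)-5-[(1S,2S,3Z)-5-(tert-butyldiphenylsilyloxy)-4-(dimethylphenylsilyl)-2-ethenyl-1-hydroxy-2-methylpent-3-en-1-yl]-4-(1,3-dioxolan-2-yl)-3-methylideneoxolan-2-one | C=C[C@](/C=C(\[Si](C)(C)c1ccccc1)CO[Si](c1ccccc1)(c1ccccc1)C(C)(C)C)(C)[C@H](O)[C@@H]1OC(=O)C(=C)[C@H]1C1OCCO1 | intermediate
23 | acetate of 22 (C9–OAc) | C=C[C@](/C=C(\[Si](C)(C)c1ccccc1)CO[Si](c1ccccc1)(c1ccccc1)C(C)(C)C)(C)[C@H](OC(C)=O)[C@@H]1OC(=O)C(=C)[C@H]1C1OCCO1 | intermediate
24 | alkenyl iodide (I in place of SiMe2Ph in 23, cis to C10) | C=C[C@](/C=C(\I)CO[Si](c1ccccc1)(c1ccccc1)C(C)(C)C)(C)[C@H](OC(C)=O)[C@@H]1OC(=O)C(=C)[C@H]1C1OCCO1 | intermediate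
25 | allylboronate (CH2Bpin in place of I in 24, cis to C10) | C=C[C@](/C=C(\CB1OC(C)(C)C(C)(C)O1)CO[Si](c1ccccc1)(c1ccccc1)C(C)(C)C)(C)[C@H](OC(C)=O)[C@@H]1OC(=O)C(=C)[C@H]1C1OCCO1 | intermediate
26 | C6 aldehyde from 25 | C=C[C@](/C=C(\CB1OC(C)(C)C(C)(C)O1)CO[Si](c1ccccc1)(c1ccccc1)C(C)(C)C)(C)[C@H](OC(C)=O)[C@@H]1OC(=O)C(=C)[C@H]1C=O | intermediate (not isolated)
27 | pinacol borate ester of 28 | C=C[C@]1(C)[C@H](OC(C)=O)[C@@H]2OC(=O)C(=C)[C@H]2[C@@H](OB3OC(C)(C)C(C)(C)O3)[C@H]1C(=C)CO[Si](c1ccccc1)(c1ccccc1)C(C)(C)C | intermediate (not isolated)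
28 | 9α-acetoxy-15-(tert-butyldiphenylsilyloxy)-6β-hydroxyelema-1,3,11(13)-trien-12,8α-olide | C=C[C@]1(C)[C@H](OC(C)=O)[C@@H]2OC(=O)C(=C)[C@H]2[C@@H](O)[C@H]1C(=C)CO[Si](c1ccccc1)(c1ccccc1)C(C)(C)C | intermediate
29 | angelic acid, (Z)-2-methylbut-2-enoic acid | C/C=C(/C)C(=O)O | starting material
30 | angelic 2,4,6-trichlorobenzoic anhydride | C/C=C(/C)C(=O)OC(=O)c1c(Cl)cc(Cl)cc1Cl | intermediate (not isolated)
31 | 9α-acetoxy-6β-angeloyloxy-15-(tert-butyldiphenylsilyloxy)elema-1,3,11(13)-trien-12,8α-olide | C=C[C@]1(C)[C@H](OC(C)=O)[C@@H]2OC(=O)C(=C)[C@H]2[C@@H](OC(=O)/C(C)=C\C)[C@H]1C(=C)CO[Si](c1ccccc1)(c1ccccc1)C(C)(C)C | intermediate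
32 | 9α-acetoxy-6β-angeloyloxy-15-hydroxyelema-1,3,11(13)-trien-12,8α-olide | C=C[C@]1(C)[C@H](OC(C)=O)[C@@H]2OC(=O)C(=C)[C@H]2[C@@H](OC(=O)/C(C)=C\C)[C@H]1C(=C)CO | intermediate
33 | 9α-acetoxy-6β-angeloyloxy-15-oxoelema-1,3,11(13)-trien-12,8α-olide (CNP0228039.1) | C=C[C@]1(C)[C@H](OC(C)=O)[C@@H]2OC(=O)C(=C)[C@H]2[C@@H](OC(=O)/C(C)=C\C)[C@H]1C(=C)C=O | target

**Count and risks**

Total: 18 steps (fragment 8: steps 1–4; lactone aldehyde 20: steps 5–10; steps 11–18 after the union). Longest linear sequence: 14 steps (steps 5–18).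

Step 15. The chair–chair transition state must carry the forming C6–O bond axial, syn to the axial C10 methyl. If this strain diverts closure through a boat-like array, or slows it enough for the β-formyl α-methylene lactone to epimerise, control at C5 and C6 is lost. Fallback, from 25 back to 28: 25 is cyclised under the same hydrolytic trigger without regard to the C6 outcome. This gives, by way of the epimeric cyclic borate ester F1, the C6-epimeric (equatorial) alcohol F2 together with 28. The mixture is oxidised with DMP to the C6 ketone F3, in which C5 can relax to the equatorial isomer. Luche reduction (NaBH4, CeCl3, MeOH, −78 °C) should then deliver hydride from the equatorial side, because the axial face of C6 is blocked by the C10 methyl, and return the axial alcohol 28. The stereocentre is then set by ketone reduction instead of allyl geometry.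

Step 4. Syn/anti exchange or η3 slip along the dienyl system in the palladium intermediate may erode the geometry at C1=C10, which would scramble C10 in step 11. Fallback, from 7 back to 22, without boron or an allyl–palladium species: 7 is converted by Corey–Kim chlorination (NCS, Me2S, CH2Cl2, −20 °C; SN2) into the allylic chloride F4. F4 is converted into the allyltrichlorosilane F5 (HSiCl3, CuCl cat., iPr2NEt, Et2O). F5 adds to aldehyde 20 in DMF at 0 °C through a closed chair transition state (Lewis-base-promoted allyltrichlorosilane addition) to give the trichlorosilyl ether F6, which aqueous NaHCO3 hydrolyses to 22.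

Step 16. Acylation of the axial C6 hydroxyl, shielded by the 1,3-diaxial C10 methyl, may be slow enough for angelate-to-tiglate isomerisation or migration of the lactone acyl group from O8 to O6 to compete. Fallback, from 28 back to 31: 28 is esterified with 2-[bis(2,2,2-trifluoroethoxy)phosphoryl]propanoic acid (DCC, DMAP cat., CH2Cl2, 0 °C) to the phosphonate ester F7. The Z-trisubstituted alkene is then built on the ester by Still–Gennari olefination (KHMDS, 18-crown-6, THF, −78 °C; then acetaldehyde), arriving at 31.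

**Further compounds**

F1 | step 15 | pinacol borate ester of the C6 epimer of 28 | C=C[C@]1(C)[C@H](OC(C)=O)[C@@H]2OC(=O)C(=C)[C@H]2[C@H](OB3OC(C)(C)C(C)(C)O3)[C@H]1C(=C)CO[Si](c1ccccc1)(c1ccccc1)C(C)(C)C
F2 | step 15 | C6 epimer of 28 (6α-hydroxy) | C=C[C@]1(C)[C@H](OC(C)=O)[C@@H]2OC(=O)C(=C)[C@H]2[C@H](O)[C@H]1C(=C)CO[Si](c1ccccc1)(c1ccccc1)C(C)(C)C
F3 | step 15 | 9α-acetoxy-15-(tert-butyldiphenylsilyloxy)-6-oxoelema-1,3,11(13)-trien-12,8α-olide | C=C[C@]1(C)[C@H](OC(C)=O)[C@@H]2OC(=O)C(=C)[C@H]2C(=O)[C@H]1C(=C)CO[Si](c1ccccc1)(c1ccccc1)C(C)(C)C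
F4 | step 4 | (2Z,4Z)-allylic chloride from 7 | ClC/C=C(/C)\C=C(/[Si](C)(C)c1ccccc1)CO[Si](c1ccccc1)(c1ccccc1)C(C)(C)C
F5 | step 4 | (2Z,4Z)-allyltrichlorosilane from F4 | Cl[Si](Cl)(Cl)C/C=C(/C)\C=C(/[Si](C)(C)c1ccccc1)CO[Si](c1ccccc1)(c1ccccc1)C(C)(C)C
F6 | step 4 | trichlorosilyl ether of 22 | C=C[C@](/C=C(\[Si](C)(C)c1ccccc1)CO[Si](c1ccccc1)(c1ccccc1)C(C)(C)C)(C)[C@H](O[Si](Cl)(Cl)Cl)[C@@H]1OC(=O)C(=C)[C@H]1C1OCCO1
F7 | step 16 | 2-[bis(2,2,2-trifluoroethoxy)phosphoryl]propanoate of 28 (both configurations at the phosphonate α-carbon) | C=C[C@]1(C)[C@H](OC(C)=O)[C@@H]2OC(=O)C(=C)[C@H]2[C@@H](OC(=O)C(C)P(=O)(OCC(F)(F)F)OCC(F)(F)F)[C@H]1C(=C)CO[Si](c1ccccc1)(c1ccccc1)C(C)(C)C
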